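The earlier runs and the new flask were generated by integration on assumed constants; the scatter is artificial.

The leftover comes first: 0.900 equiv of solid reagent, the limiting reagent, leaves 10.0% of the substrate in the theta flask without a partner to meet. What I have to decide is whether the next charge goes into free catalyst or into the dissolving of the solid.

common to all: substrate 1.4 M

| flask | solid reagent | free catalyst | remark | time |
|---|---|---|---|---|
| theta | 0.90 equiv | 10 mol% | the very flask that is asked about, followed so far |  |
| epsilon | 0.90 equiv | 6.7 mol% | run made earlier |  |
| flask | 0.900 equiv | 10 mol% |  | 80 min |

| run | time / min | product / % | substrate / % |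
|---|---|---|---|
| theta | 3.00 | 3.9 | 89.5 |
| theta | 5.00 | 8.7 | 85.1 |
| theta | 8.00 | 15.5 | 78.3 |
| theta | 12.0 | 25.1 | 69.7 |
| theta | 15.0 | 30.6 | 64.0 |
| theta | 25.0 | 46.8 | 47.0 |
| theta | 40.0 | 65.0 | 30.0 |
| epsilon | 6.00 | 8.2 | 88.3 |
| epsilon | 10.0 | 14.4 | 81.8 |
| epsilon | 15.0 | 22.1 | 74.4 |
| epsilon | 25.0 | 35.1 | 61.1 |
| epsilon | 30.0 | 41.3 | 55.4 |
| epsilon | 50.0 | 59.6 | 37.3 |
| epsilon | 80.0 | 75.3 | 21.2 |

(standard deviation of a reading: 0.3 percentage points)

- solid, in amounts per volume of the solution: solid reagent
- the numbers in the tables scatter by 0.3 percentage points (one standard deviation)
- on the list of suspects stand: substrate + free catalyst -> catalyst intermediate A; solid reagent <-> partner; partner + catalyst intermediate A -> catalyst intermediate B; catalyst intermediate B -> free catalyst + product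
- at the start none of the solid reagent is in solution

* product at 80 min, in percent of the substrate charged
* concentration of partner in solution at 20 min, in percent of saturation
* the change that raises the amount of product at 80 min, in percent of the substrate charged most ("none" if none brings more than 2 percentage points) (grey / amber / green / none)
* amount of product at 80 min, in percent of the substrate charged, after amber

- grey: doubling the amount of free catalyst, all else as stated
- amber: doubling the dissolution coefficient of the solid reagent, all else as stated
- green: doubling the solubility of the solid reagent, all else as stated

I follow one concentration, the headroom H: the reagent charged, as a concentration, minus the product formed. Once the solid is in solution and little sits in catalyst intermediate B, H is the partner concentration. In the theta flask H falls from 0.605 M at 25.0 min to 0.350 M at 40.0 min. I read that as a pseudo-first-order constant, the fractional loss of headroom per minute, k_H = 0.0365 /min. The last two readings of the epsilon run give 0.0242 /min, and the ratio of the two constants, 0.663, is about the same as the loading ratio of 0.670. So I take k_H as proportional to the catalyst loading, and I expect amber and green to stay below 2 percentage points.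

Carrying H from 40.0 min to 80 min with k_H, my own reckoning gives 84.2% of product, and I put the amber flask at the same figure. I take doubled catalyst as doubled time, which gives by my reckoning 89.7%, a gain of 5.5 points, so I charge more free catalyst and leave the solid alone. Carried back to 20 min, k_H puts H at 0.726 M; I can read no solubility from these readings, so I give no percentage of saturation.

The forecast says 86%, 77% of saturation, grey as the best change and 86.8% after amber, holding that “Doubling catalyst gets closest to the cap”. Its yield stands higher than mine, but its choice is the same.

The flask gives 84.5%, 57.7% of saturation, grey as the best change with a gain of 5.1 points, and 84.5% after amber.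

    substrate + free catalyst → catalyst intermediate A (k = 0.00770 /M/s)
    solid reagent ⇌ partner, rate k2*(cs2 - [partner]) while solid is left; crystals form when [partner] > cs2 (solubility = 1.20 M, k = 0.0150 /s)
    partner + catalyst intermediate A → catalyst intermediate B (k = 0.00860 /M/s)
    catalyst intermediate B → free catalyst + product (k = 0.0320 /s)

At 80.0 min the flask holds 0.0754 M of partner, and k_H carried from 40.0 min gives 0.0813 M. The neighbouring flask stopped at 20 min holds 0.692 M of partner against my 0.726 M, which over the saturation of 1.2 M is 60.5%, where the flask gives 57.7%.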